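(Readings and results are calculated with made-up constants, and the scatter is random.)

**The debt.** 20.0 turnovers per catalyst charged: that is what this flask owes at the moment asked about, with 20% of the substrate converted at a loading of 1 mol%.

- larch: substrate 0.19 M; reagent 4 equiv; free catalyst 1 mol%; the very flask that is asked about, followed so far
- flask: substrate 0.19 M; reagent 4.00 equiv; free catalyst 1 mol%

larch run (percent of the substrate charged)

| time / min | target / % | substrate / % |
|---|---|---|
| 0.667 | 32 | 66 |
| 1.33 | 53 | 45 |
| 2.00 | 63 | 36 |
| 2.50 | 72 | 28 |
| 3.00 | 78 | 24 |

(readings scatter by 1.5 percentage points)

- the numbers in the tables scatter by 1.5 percentage points (one standard deviation)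
- no earlier run changes the charge of free catalyst; that part of a forecast is a guess
- no earlier run changes the charge of reagent; that part of a forecast is a guess

* apparent order in free catalyst when 20% of the substrate are converted (percent change of the rate of making target for one percent more free catalyst charged)
* apparent order in reagent when 20% of the substrate are converted (percent change of the rate of making target for one percent more reagent charged)
* factor on the rate of making target when 20% of the substrate are converted if free catalyst is charged twice over

**Two clocks.** The larch run is this flask, followed so far. Its first reading, taken as a first-order fall of c(substrate), gives a constant of 0.623 /min, so I reckon the debt paid by 0.358 min, the look time, the time to reach that conversion. Between the third and last readings the same constant reads 0.405 /min. I assume this drift is the catalyst ageing, and as a reading from scattered points it gives an ageing time of 5.04 min. On that assumption, a doubled charge that reaches the same conversion in half the look time has less ageing behind it.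

**My reckoning.** The look time is far shorter than the ageing time, at a ratio of 0.0710. So, on my assumption, I commit to a factor of 2.07 on doubling and an order in catalyst of 1.05. For reagent the run gives me no handle.

**The forecast.** It says 0.9 (0.5 to 1.3) in catalyst, 0.6 (0 to 1.1) in reagent and a factor of 1.9 (1.4 to 2.5), on the ground: "A catalytic rate is usually about first order in catalyst, slightly less if there is saturation or a side equilibrium". Its catalyst order is lower than mine.

**The flask.**

    free catalyst ⇌ dormant form (K = 7.70, k = 0.0750 /s)
    catalyst intermediate A ⇌ catalyst intermediate B (K = 4.80, k = 78.0 /s)
    catalyst intermediate C → free catalyst + target (k = 1.50 /s)
    reagent + catalyst intermediate B → catalyst intermediate C (k = 41.0 /M/s)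
    substrate + free catalyst ⇌ catalyst intermediate A (K = 3.20 /M, k = 43.0 /M/s)

The flask gives 1.3 in free catalyst, 0.084 in reagent and a factor of 2.29. The dormant form, an off-cycle species, already holds 37.3% of the catalyst at 0.600 min. The relaxation half-life of free catalyst and dormant form, by that step alone, is 0.136 min, so my look time spans 2.63 of them. At a charge twice over, with the look time taken at half of mine, it spans 1.32.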